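The hydrindane is opened between the methylidene-bearing carbon C4 and the acyloxy-bearing carbon C5 of its six-membered ring (indane numbering), i.e. across the 2-methylidenecyclohexanol unit. An intramolecular Nozaki–Hiyama–Kishi reaction forges this bond: a 1-iodoethenyl group adds to an aldehyde, closing the cyclohexane ring trans onto a finished cyclopentanone and creating the exocyclic alkene and the C5 carbinol in one operation. The precursor is a 2,3,4,5-tetrasubstituted cyclopentanone that already carries both other esters; its aldehyde arm with the isopropyl stereocentre stems from ozonolytic opening of (R)-p-menth-1-ene, and the five-membered ring is built on that chain by conjugate addition and aldol condensation.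

Key step: step 13

Remark: (R)-p-menth-1-ene (the partial-hydrogenation product of (R)-limonene), (2R)-2-methylbutanoic acid and (2E)-3-methylpent-2-enoic acid are taken as purchasable.

Step 1
Reactants: 1 (4R)-1-methyl-4-(propan-2-yl)cyclohex-1-ene
Product: 2 (5R)-7,7-dimethoxy-5-(propan-2-yl)heptan-2-one
Conditions: O3, CH2Cl2/MeOH, −78 °C; TsOH (cat.), 25 °C; Me2S
Reagents that add atoms: ozone, O=[O+][O-]; methanol, CO
Why: Ozonolysis of the trisubstituted ring alkene in methanol should place the carbonyl oxide on the more substituted carbon, so that acid acetalises only the aldehyde terminus and reductive work-up frees the methyl ketone, the isopropyl stereocentre being untouched.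

Step 2
Reactants: 2 (5R)-7,7-dimethoxy-5-(propan-2-yl)heptan-2-one
Product: 3 trimethyl{[(2Z,5R)-7,7-dimethoxy-5-(propan-2-yl)hept-2-en-2-yl]oxy}silane
Conditions: BrMgN(i-Pr)2, Me3SiCl, Et3N, HMPA, Et2O, 25 °C
Reagents that add atoms: chlorotrimethylsilane, C[Si](C)(C)Cl
Why: Equilibrating magnesium amide enolisation with O-silylation should give the more substituted (thermodynamic) silyl enol ether, which determines the site of the coming dehydrogenation while the acetal survives the basic medium.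

Step 3
Reactants: 3 trimethyl{[(2Z,5R)-7,7-dimethoxy-5-(propan-2-yl)hept-2-en-2-yl]oxy}silane
Product: 4 (3E,5R)-7,7-dimethoxy-5-(propan-2-yl)hept-3-en-2-one
Conditions: Pd(OAc)2 (10 mol%), O2 (1 atm), DMSO, 25 °C
Reagents that add atoms: none
Why: Saegusa–Ito oxidation: the palladium enolate formed from the silyl enol ether undergoes β-hydride elimination to the conjugated (E)-enone and oxygen returns palladium to the divalent state.

Step 4
Reactants: 4 (3E,5R)-7,7-dimethoxy-5-(propan-2-yl)hept-3-en-2-one; 5 [(1E)-prop-1-en-1-yl]boronic acid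
Product: 6 (4S,5R)-7,7-dimethoxy-4-[(1E)-prop-1-en-1-yl]-5-(propan-2-yl)heptan-2-one
Conditions: [Rh(OH)((R)-binap)]2 (3 mol% Rh), dioxane/H2O (10:1), 40 °C
Reagents that add atoms: none
Why: Hayashi–Miyaura reaction (rhodium-catalysed asymmetric 1,4-addition): the alkenylrhodium formed by transmetalation inserts the (E)-enone and water protonates the oxa-π-allyl, the new C4 centre (4S) being set by the (R)-BINAP catalyst, which selects the Cβ face, and not by the neighbouring C5 centre.

Step 5
Reactants: 6 (4S,5R)-7,7-dimethoxy-4-[(1E)-prop-1-en-1-yl]-5-(propan-2-yl)heptan-2-one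
Product: 8 (4S)-4-[(3R)-1,1-dimethoxy-4-methylpentan-3-yl]cyclopent-2-en-1-one, via keto aldehyde 7 (not isolated)
Conditions: O3, CH2Cl2, −78 °C; PPh3; concentrate; then KOH, MeOH, 0 °C
Reagents that add atoms: ozone, O=[O+][O-] (its oxygen is carried by 7 and leaves as water in the condensation)
Why: Ozonolysis unmasks the propenyl group as an aldehyde and base then drives the intramolecular aldol condensation of the methyl ketone onto it to the 4-substituted cyclopent-2-enone, cold dilute base being chosen so that the centre α to the aldehyde closes the ring before it can epimerise.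

Step 6
Reactants: 8 (4S)-4-[(3R)-1,1-dimethoxy-4-methylpentan-3-yl]cyclopent-2-en-1-one; 9 acetaldehyde
Product: 10 (4S,5R)-4-[(3R)-1,1-dimethoxy-4-methylpentan-3-yl]-5-[(1S)-1-hydroxyethyl]cyclopent-2-en-1-one
Conditions: LiN(i-Pr)2, THF, −78 °C; Cp2ZrCl2, −78 to −30 °C; then 9, −78 °C
Reagents that add atoms: none
Why: Zirconium-enolate aldol addition: kinetic α′-deprotonation and transmetalation give an enolate that adds syn-selectively whatever its geometry, which should set the (1S)-carbinol, while the aldehyde approaches C5 anti to the C4 side chain and so sets the 4,5-trans relationship.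

Step 7
Reactants: 10 (4S,5R)-4-[(3R)-1,1-dimethoxy-4-methylpentan-3-yl]-5-[(1S)-1-hydroxyethyl]cyclopent-2-en-1-one
Product: 11 (1S)-1-[(1R,5S)-5-[(3R)-1,1-dimethoxy-4-methylpentan-3-yl]-2-oxocyclopent-3-en-1-yl]ethyl acetate
Conditions: Ac2O, pyridine, DMAP (cat.), CH2Cl2, 0 °C
Reagents that add atoms: acetic anhydride, CC(=O)OC(C)=O
Why: O-Acetylation of the secondary alcohol installs the acetate of the target directly, the low temperature keeping the β-acetoxy ketone from eliminating.

Step 8
Reactants: 11 (1S)-1-[(1R,5S)-5-[(3R)-1,1-dimethoxy-4-methylpentan-3-yl]-2-oxocyclopent-3-en-1-yl]ethyl acetate; 12 (1-bromoethenyl)trimethylsilane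
Product: 14 (1S)-1-[(1R,4R,5S)-5-[(3R)-1,1-dimethoxy-4-methylpentan-3-yl]-2-[(trimethylsilyl)oxy]-4-[1-(trimethylsilyl)ethenyl]cyclopent-2-en-1-yl]ethyl acetate, via Grignard reagent 13 (not isolated)
Conditions: 12, Mg, THF, 25 °C; then CuBr·SMe2 (10 mol%), Me3SiCl, HMPA, 11, THF, −78 °C; Et3N
Reagents that add atoms: chlorotrimethylsilane, C[Si](C)(C)Cl; magnesium, [Mg] (held only in 13)
Why: Copper-catalysed conjugate addition with silyl trapping: the 1-silylvinyl group should add to the enone β-carbon anti to the adjacent side chain (trans relationship of the two future ring-fusion carbons), and the enolate is trapped regiospecifically as its silyl enol ether on the unsubstituted side of the ketone.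

Step 9
Reactants: 14 (1S)-1-[(1R,4R,5S)-5-[(3R)-1,1-dimethoxy-4-methylpentan-3-yl]-2-[(trimethylsilyl)oxy]-4-[1-(trimethylsilyl)ethenyl]cyclopent-2-en-1-yl]ethyl acetate
Product: 16 (1S)-1-[(1R,3S,4R,5S)-5-[(3R)-1,1-dimethoxy-4-methylpentan-3-yl]-3-hydroxy-2-oxo-4-[1-(trimethylsilyl)ethenyl]cyclopentyl]ethyl acetate, via silyloxy ketone 15 (not isolated)
Conditions: DMDO, acetone/CH2Cl2, −78 to −20 °C; then AcOH, THF/H2O, 0 °C
Reagents that add atoms: dimethyldioxirane, CC1(C)OO1
Why: Rubottom oxidation: the silyl enol ether is epoxidised far faster than the vinylsilane and from the face anti to the neighbouring silylethenyl group, so that silyl migration and hydrolysis should give the α-hydroxy ketone with the hydroxyl trans to that group.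

Step 10
Reactants: 16 (1S)-1-[(1R,3S,4R,5S)-5-[(3R)-1,1-dimethoxy-4-methylpentan-3-yl]-3-hydroxy-2-oxo-4-[1-(trimethylsilyl)ethenyl]cyclopentyl]ethyl acetate; 17 (2R)-2-methylbutanoic acid
Product: 18 (1R,2R,3S,4R)-4-[(1S)-1-(acetyloxy)ethyl]-3-[(3R)-1,1-dimethoxy-4-methylpentan-3-yl]-5-oxo-2-[1-(trimethylsilyl)ethenyl]cyclopentyl (2R)-2-methylbutanoate
Conditions: PPh3, DIAD, toluene, 0 to 25 °C
Reagents that add atoms: none
Why: Mitsunobu reaction: the activated α-ketol is displaced by the carboxylate with inversion, which should turn the trans-hydroxyl into the cis-acyloxy group of the target and installs the (2R)-2-methylbutanoate in the same operation.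

Step 11
Reactants: 18 (1R,2R,3S,4R)-4-[(1S)-1-(acetyloxy)ethyl]-3-[(3R)-1,1-dimethoxy-4-methylpentan-3-yl]-5-oxo-2-[1-(trimethylsilyl)ethenyl]cyclopentyl (2R)-2-methylbutanoate
Product: 19 (1R,2R,3S,4R)-4-[(1S)-1-(acetyloxy)ethyl]-3-[(3R)-1,1-dimethoxy-4-methylpentan-3-yl]-2-(1-iodoethenyl)-5-oxocyclopentyl (2R)-2-methylbutanoate
Conditions: NIS, MeCN/ClCH2CN (4:1), 0 to 25 °C
Reagents that add atoms: N-iodosuccinimide, O=C1CCC(=O)N1I
Why: Iododesilylation: ipso attack of the iodonium source on the vinylsilane and loss of silicon should give the 1-iodoethenyl group under neutral conditions that leave esters, ketone and acetal alone.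

Step 12
Reactants: 19 (1R,2R,3S,4R)-4-[(1S)-1-(acetyloxy)ethyl]-3-[(3R)-1,1-dimethoxy-4-methylpentan-3-yl]-2-(1-iodoethenyl)-5-oxocyclopentyl (2R)-2-methylbutanoate
Product: 20 (1R,2R,3S,4R)-4-[(1S)-1-(acetyloxy)ethyl]-2-(1-iodoethenyl)-3-[(3R)-4-methyl-1-oxopentan-3-yl]-5-oxocyclopentyl (2R)-2-methylbutanoate
Conditions: LiBF4, MeCN/H2O (50:1), 25 °C
Reagents that add atoms: water, O
Why: Mild Lewis-acid-mediated acetal hydrolysis frees the aldehyde under conditions too weak to cleave the esters or to epimerise the α-acyloxy ketone.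

Step 13
Reactants: 20 (1R,2R,3S,4R)-4-[(1S)-1-(acetyloxy)ethyl]-2-(1-iodoethenyl)-3-[(3R)-4-methyl-1-oxopentan-3-yl]-5-oxocyclopentyl (2R)-2-methylbutanoate
Product: 21 (1R,3R,3aS,5S,7R,7aR)-1-[(1S)-1-(acetyloxy)ethyl]-5-hydroxy-4-methylidene-2-oxo-7-(propan-2-yl)octahydro-1H-inden-3-yl (2R)-2-methylbutanoate
Conditions: CrCl2 (8 equiv), NiCl2 (2 mol%), degassed DMSO, 25 °C, high dilution (0.005 M)
Reagents that add atoms: none
Why: Nozaki–Hiyama–Kishi reaction: zerovalent nickel (made from NiCl2 by CrCl2) inserts into the C–I bond, the alkenyl group passes to trivalent chromium and the alkenylchromium adds to the aldehyde, divalent chromium being the stoichiometric reductant. The closest known reaction type is the intramolecular nickel/chromium coupling of 2-iodoalk-1-enes with aldehydes to give 2-methylidenecycloalkanols. The cyclohexane ring closes in the 6-exo-trig mode, the alkenyl carbon attacking the exocyclic C=O. The new C5 carbinol centre should be set by a chair-like transition state in which the isopropyl group and both bonds to the cyclopentanone are equatorial and the C–O(Cr) bond is axial, which avoids allylic 1,3-strain with the methylidene group and leads to the 5S alcohol. The step needs aldehyde-over-ketone and aldehyde-over-ester selectivity, which the low basicity and aldehyde preference of alkenylchromium reagents secure, and the trans ring fusion follows from the trans arrangement of the two reacting arms on the cyclopentanone, which is in place after step 8.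

Step 14
Reactants: 21 (1R,3R,3aS,5S,7R,7aR)-1-[(1S)-1-(acetyloxy)ethyl]-5-hydroxy-4-methylidene-2-oxo-7-(propan-2-yl)octahydro-1H-inden-3-yl (2R)-2-methylbutanoate; 22 (2E)-3-methylpent-2-enoic acid
Product: 23 (1R,3R,3aS,5S,7R,7aR)-1-[(1S)-1-(acetyloxy)ethyl]-3-{[(2R)-2-methylbutanoyl]oxy}-4-methylidene-2-oxo-7-(propan-2-yl)octahydro-1H-inden-5-yl (2E)-3-methylpent-2-enoate
Conditions: DCC, DMAP (cat.), CH2Cl2, 0 to 25 °C
Reagents that add atoms: none
Why: Steglich esterification acylates the only free hydroxyl with retention at C5, catalytic DMAP at low temperature being chosen to avoid isomerisation of the (E)-enoate.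

Compound list
1 | (4R)-1-methyl-4-(propan-2-yl)cyclohex-1-ene, (R)-p-menth-1-ene | CC1=CC[C@H](C(C)C)CC1 | starting material
2 | (5R)-7,7-dimethoxy-5-(propan-2-yl)heptan-2-one | CC(=O)CC[C@@H](C(C)C)CC(OC)OC | intermediate
3 | trimethyl{[(2Z,5R)-7,7-dimethoxy-5-(propan-2-yl)hept-2-en-2-yl]oxy}silane | C/C(O[Si](C)(C)C)=C/C[C@@H](C(C)C)CC(OC)OC | intermediate
4 | (3E,5R)-7,7-dimethoxy-5-(propan-2-yl)hept-3-en-2-one | CC(=O)/C=C/[C@@H](C(C)C)CC(OC)OC | intermediate
5 | [(1E)-prop-1-en-1-yl]boronic acid | C/C=C/B(O)O | starting material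
6 | (4S,5R)-7,7-dimethoxy-4-[(1E)-prop-1-en-1-yl]-5-(propan-2-yl)heptan-2-one | CC(=O)C[C@@H](/C=C/C)[C@@H](C(C)C)CC(OC)OC | intermediate
7 | (2R,3R)-5,5-dimethoxy-2-(2-oxopropyl)-3-(propan-2-yl)pentanal | CC(=O)C[C@@H](C=O)[C@@H](C(C)C)CC(OC)OC | intermediate
8 | (4S)-4-[(3R)-1,1-dimethoxy-4-methylpentan-3-yl]cyclopent-2-en-1-one | O=C1C=C[C@@H]([C@@H](C(C)C)CC(OC)OC)C1 | intermediate
9 | acetaldehyde | CC=O | starting material
10 | (4S,5R)-4-[(3R)-1,1-dimethoxy-4-methylpentan-3-yl]-5-[(1S)-1-hydroxyethyl]cyclopent-2-en-1-one | O=C1C=C[C@@H]([C@@H](C(C)C)CC(OC)OC)[C@@H]1[C@H](C)O | intermediate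
11 | (1S)-1-[(1R,5S)-5-[(3R)-1,1-dimethoxy-4-methylpentan-3-yl]-2-oxocyclopent-3-en-1-yl]ethyl acetate | O=C1C=C[C@@H]([C@@H](C(C)C)CC(OC)OC)[C@@H]1[C@H](C)OC(C)=O | intermediate
12 | (1-bromoethenyl)trimethylsilane | C=C(Br)[Si](C)(C)C | starting material
13 | [1-(trimethylsilyl)ethenyl]magnesium bromide | C=C([Mg]Br)[Si](C)(C)C | intermediate
14 | (1S)-1-[(1R,4R,5S)-5-[(3R)-1,1-dimethoxy-4-methylpentan-3-yl]-2-[(trimethylsilyl)oxy]-4-[1-(trimethylsilyl)ethenyl]cyclopent-2-en-1-yl]ethyl acetate | C[Si](C)(C)OC1=C[C@H](C(=C)[Si](C)(C)C)[C@@H]([C@@H](C(C)C)CC(OC)OC)[C@@H]1[C@H](C)OC(C)=O | intermediate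
15 | (1S)-1-[(1R,3S,4R,5S)-5-[(3R)-1,1-dimethoxy-4-methylpentan-3-yl]-2-oxo-3-[(trimethylsilyl)oxy]-4-[1-(trimethylsilyl)ethenyl]cyclopentyl]ethyl acetate | O=C1[C@@H](O[Si](C)(C)C)[C@H](C(=C)[Si](C)(C)C)[C@@H]([C@@H](C(C)C)CC(OC)OC)[C@@H]1[C@H](C)OC(C)=O | intermediate
16 | (1S)-1-[(1R,3S,4R,5S)-5-[(3R)-1,1-dimethoxy-4-methylpentan-3-yl]-3-hydroxy-2-oxo-4-[1-(trimethylsilyl)ethenyl]cyclopentyl]ethyl acetate | O=C1[C@@H](O)[C@H](C(=C)[Si](C)(C)C)[C@@H]([C@@H](C(C)C)CC(OC)OC)[C@@H]1[C@H](C)OC(C)=O | intermediate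
17 | (2R)-2-methylbutanoic acid | CC[C@@H](C)C(=O)O | starting material
18 | (1R,2R,3S,4R)-4-[(1S)-1-(acetyloxy)ethyl]-3-[(3R)-1,1-dimethoxy-4-methylpentan-3-yl]-5-oxo-2-[1-(trimethylsilyl)ethenyl]cyclopentyl (2R)-2-methylbutanoate | O=C1[C@H](OC(=O)[C@H](C)CC)[C@H](C(=C)[Si](C)(C)C)[C@@H]([C@@H](C(C)C)CC(OC)OC)[C@@H]1[C@H](C)OC(C)=O | intermediate
19 | (1R,2R,3S,4R)-4-[(1S)-1-(acetyloxy)ethyl]-3-[(3R)-1,1-dimethoxy-4-methylpentan-3-yl]-2-(1-iodoethenyl)-5-oxocyclopentyl (2R)-2-methylbutanoate | O=C1[C@H](OC(=O)[C@H](C)CC)[C@H](C(=C)I)[C@@H]([C@@H](C(C)C)CC(OC)OC)[C@@H]1[C@H](C)OC(C)=O | intermediate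
20 | (1R,2R,3S,4R)-4-[(1S)-1-(acetyloxy)ethyl]-2-(1-iodoethenyl)-3-[(3R)-4-methyl-1-oxopentan-3-yl]-5-oxocyclopentyl (2R)-2-methylbutanoate | O=C1[C@H](OC(=O)[C@H](C)CC)[C@H](C(=C)I)[C@@H]([C@@H](C(C)C)CC=O)[C@@H]1[C@H](C)OC(C)=O | intermediate
21 | (1R,3R,3aS,5S,7R,7aR)-1-[(1S)-1-(acetyloxy)ethyl]-5-hydroxy-4-methylidene-2-oxo-7-(propan-2-yl)octahydro-1H-inden-3-yl (2R)-2-methylbutanoate | C=C1[C@@H]2[C@H]([C@H]([C@H](C)OC(C)=O)C(=O)[C@@H]2OC(=O)[C@H](C)CC)[C@@H](C(C)C)C[C@@H]1O | intermediate
22 | (2E)-3-methylpent-2-enoic acid | CC/C(C)=C/C(=O)O | starting material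
23 | (1R,3R,3aS,5S,7R,7aR)-1-[(1S)-1-(acetyloxy)ethyl]-3-{[(2R)-2-methylbutanoyl]oxy}-4-methylidene-2-oxo-7-(propan-2-yl)octahydro-1H-inden-5-yl (2E)-3-methylpent-2-enoate | C=C1[C@@H]2[C@H]([C@H]([C@H](C)OC(C)=O)C(=O)[C@@H]2OC(=O)[C@H](C)CC)[C@@H](C(C)C)C[C@@H]1OC(=O)/C=C(\C)CC | target

Total step count: 14. Longest linear sequence: 14 steps (1 to 23).

Steps most likely to fail

Step 4. The chiral catalyst and the existing C5 stereocentre may be mismatched, so that the propenyl group is delivered with poor facial selectivity, or the branched β-carbon may react so slowly that protodeboronation takes over. The fallback replaces catalyst control by chirality transfer. It sets out from enone 4, which is reduced by Corey–Bakshi–Shibata reduction ((R)-2-methyl-CBS-oxazaborolidine, catecholborane, toluene, −78 °C) to (2S,3E,5R)-7,7-dimethoxy-5-(propan-2-yl)hept-3-en-2-ol F1. Acid-catalysed exchange with 2-methoxypropene gives the allyl isopropenyl ether 2-{[(2S,3E,5R)-7,7-dimethoxy-5-(propan-2-yl)hept-3-en-2-yl]oxy}prop-1-ene F2. On heating (xylene, 140 °C, sealed tube) this should undergo Claisen rearrangement through a chair with the carbinol methyl equatorial, passing the carbinol configuration on to C4. The product is ketone 6, where the route is rejoined.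

Step 10. The hindered α-ketol may be activated and then eliminate, or the carboxylate may fail to reach the backside next to the silylethenyl group, so that inversion is incomplete. The fallback delivers the acyloxy group intramolecularly. It sets out from enone 11: the copper-catalysed addition of 13 is quenched with (2R)-2-methylbutanoic anhydride F3 (from 17 and DCC) instead of Me3SiCl. This should give the enol ester (3R,4S,5R)-5-[(1S)-1-(acetyloxy)ethyl]-4-[(3R)-1,1-dimethoxy-4-methylpentan-3-yl]-3-[1-(trimethylsilyl)ethenyl]cyclopent-1-en-1-yl (2R)-2-methylbutanoate F4. DMDO epoxidises it anti to the silylethenyl group to the enol ester epoxide F5 (the 1-acyloxy-6-oxabicyclo[3.1.0]hexane with the oxirane on the face opposite that group). Heating (toluene, 110 °C) should shift the acyloxy group to the neighbouring carbon by backside opening of the epoxide, i.e. with inversion. This gives 18, where the route is rejoined.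

Step 13. The aldehyde has no stereocentre next to it, so the alkenylchromium may add with poor facial selectivity and give the C5 epimer of the alcohol as well or instead. The fallback makes the ring closure stereoconvergent; it sets out from 20 and returns at 23. After the same ring closure the epimers are separated. The (5R)-alcohol (1R,3R,3aS,5R,7R,7aR)-1-[(1S)-1-(acetyloxy)ethyl]-5-hydroxy-4-methylidene-2-oxo-7-(propan-2-yl)octahydro-1H-inden-3-yl (2R)-2-methylbutanoate F6 is esterified with 22 under Mitsunobu conditions (PPh3, DIAD, toluene, 0 °C), which should give 23 with inversion. Any (5S)-alcohol 21 goes through step 14 unchanged.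

Further compounds
F1 | step 4 | (2S,3E,5R)-7,7-dimethoxy-5-(propan-2-yl)hept-3-en-2-ol | C[C@H](O)/C=C/[C@@H](C(C)C)CC(OC)OC
F2 | step 4 | 2-{[(2S,3E,5R)-7,7-dimethoxy-5-(propan-2-yl)hept-3-en-2-yl]oxy}prop-1-ene | CC(=C)O[C@@H](C)/C=C/[C@@H](C(C)C)CC(OC)OC
F3 | step 10 | (2R)-2-methylbutanoic anhydride | CC[C@@H](C)C(=O)OC(=O)[C@H](C)CC
F4 | step 10 | (3R,4S,5R)-5-[(1S)-1-(acetyloxy)ethyl]-4-[(3R)-1,1-dimethoxy-4-methylpentan-3-yl]-3-[1-(trimethylsilyl)ethenyl]cyclopent-1-en-1-yl (2R)-2-methylbutanoate | CC[C@@H](C)C(=O)OC1=C[C@H](C(=C)[Si](C)(C)C)[C@@H]([C@@H](C(C)C)CC(OC)OC)[C@@H]1[C@H](C)OC(C)=O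
F5 | step 10 | enol ester epoxide of F4, oxirane anti to the silylethenyl group (1-acyloxy-6-oxabicyclo[3.1.0]hexane) | CC[C@@H](C)C(=O)O[C@]12O[C@H]1[C@H](C(=C)[Si](C)(C)C)[C@@H]([C@@H](C(C)C)CC(OC)OC)[C@@H]2[C@H](C)OC(C)=O
F6 | step 13 | (1R,3R,3aS,5R,7R,7aR)-1-[(1S)-1-(acetyloxy)ethyl]-5-hydroxy-4-methylidene-2-oxo-7-(propan-2-yl)octahydro-1H-inden-3-yl (2R)-2-methylbutanoate | C=C1[C@@H]2[C@H]([C@H]([C@H](C)OC(C)=O)C(=O)[C@@H]2OC(=O)[C@H](C)CC)[C@@H](C(C)C)C[C@H]1O
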